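## Analysis of the target

The target 21 is a 1H-isochromene: a 2H-pyran (O2, C1, C8a, C4a, C4, C3) fused through C4a=C8a to a cyclohexenone (C4a, C5, C6, C7, C8, C8a). C3 carries an (E)-propenyl group, so O2, C3=C4, C4a=C8a and the C8 carbonyl form one push–pull chromophore. There are two adjacent stereocentres. C6 (S) is a secondary carbinol. C7 (R) is fully substituted and carries a methyl group and the 4-hydroxy-2-methoxy-6-methylbenzoyloxy group. The two oxygens are trans, and the C7 methyl is cis to the C6 hydroxyl. Sensitive features are the dienol ether (acid), the C6 hydroxyl beta to the C8 ketone (retro-aldol, dehydration), the ester beside a free hydroxyl (acyl shift under base), the free phenol and the (E)-alkene. The hard parts are the quaternary alpha-acyloxy ketone C7 with defined configuration relative to C6, and the ester, which joins a tertiary alcohol to a 2,6-disubstituted benzoic acid. The strategy rests on C7 (methyl, oxygen) beside the C8 ketone being a tertiary alpha-ketol. That is the product pattern of a 1,2-shift in a 1-acetylcyclopentenol in which C8 is still the carbinol carbon and the acetyl carbon is the future C7. The carbocycle can therefore be built one atom smaller, and C7 can be created from C6 by a suprafacial shift.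

## Retrosynthetic reasoning

Pyran last. The O2–C3 bond of 21 is cut, which leads back to the ynenone triol 20. The dienol ether is the most acid-sensitive part of the molecule, so it should not be carried through other steps. The forward reaction is a 6-endo addition of the C1 hydroxyl to the alkyne. The alkyne is polarised by the C8 ketone through C8a=C4a, so its distal carbon C3 is the electrophilic one.

Protecting groups. 20 comes from its tris-silyl derivative 19 by one global desilylation. No skeletal bond is cut. The fluoride step is thereby placed before the dienol ether exists, and the C1 and C6 oxygens need not be distinguished.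

Ester. The acyl–oxygen bond at C7 of 19 is cut, giving the tertiary ketol 14 and the acid chloride 17. 17 comes from the purchased acid 15 through its bis-silyl derivative 16. The bond is cut here because 14 is exactly the compound that the ring expansion delivers. The forward reaction must acylate a hindered tertiary alkoxide with a hindered acyl donor and is treated as a risk.

Ring expansion (key disconnection). In 14 the C6–C7 bond is cut and C6 is reconnected to C8. This gives the 1-acetylcyclopent-2-en-1-ol 13, in which the acetyl group is cis to the C6 silyl ether. The gain is that the quaternary centre C7 is not built by an intermolecular reaction. It arises from a carbonyl carbon onto which C6 is delivered from a defined face, so its configuration is tied to C8, which in turn is tied to C6. The forward reaction must move C6 and not the alkenyl carbon C8a, and must go through the chelated rotamer.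

Enyne. 13 is the oxidation product of diol 12. In 12 the bond between the alkyne and the propenyl carbon is cut, giving the terminal alkyne 10 and the vinyl bromide 11 (Sonogashira coupling). The propenyl group is attached only at this stage, after the dihydroxylation, so that the oxidant never has to choose between two reactive alkenes. Until then the alkyne carries a trimethylsilyl cap (9).

Ketol oxygens. The two C–O bonds at C8 and at the side-chain carbon of 9 are cut, giving the exocyclic ethylidene compound 8. Nucleophiles add to the C8 ketone anti to the C6 silyl ether and would place the carbon chain trans to it. A face-selective dihydroxylation of the alkene anti to the silyl ether places the C8 oxygen trans and the carbon chain cis, as 13 requires. 8 comes from ketone 7 by cutting the exocyclic C=C bond (Wittig).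

Carbonyl transposition. Enone 7 is traced to the tertiary alkynyl carbinol 6 by an oxidative 1,3-transposition. In 6 the bond between the ring and the alkyne is cut, giving enone 3 and the alkyne 4. This puts the ketone next to the silyloxy carbon and the alkyne on the former carbonyl carbon. The stereocentre of a purchased 4-silyloxycyclopentenone thereby becomes C6, and no asymmetric oxidation is needed.

Hydroxymethyl group. In 3 the bond between C8a and C1 is cut. This leads through the alcohol 2 to the purchased enone 1 (Morita–Baylis–Hillman hydroxymethylation, then silylation).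

## Alternatives that were turned down

Alternative 1: The C5–C6 bond is cut. The precursor is the monocyclic keto aldehyde A2, a 2H-pyran with a methyl group on C4a and the chain C8(=O)–C7(Me)(OAr)–CHO on C8a. In the forward step A2 is enolised through the C4a methyl group with a silyl triflate and an amine to the silyl dienol ether A3. Its terminal carbon adds to the C6 aldehyde under a boron Lewis acid (vinylogous Mukaiyama aldol) and gives A1, the target with the phenol silylated. For it: the ring closure comes last, the ester is already in place, and only a phenol deprotection remains after the key step. On convergence and on the number of steps after the key step it is stronger than the chosen route. Against it: A2 holds the quaternary C7 between a ketone and an aldehyde, so the formyl group is easily lost by retro-Claisen cleavage. C7 must be made as a single enantiomer in an open chain with no neighbouring centre to control it. The C6 configuration would depend on 1,2-induction from a centre whose methyl and aroyloxy groups differ little. A monocyclic 2H-pyran such as A2 can open electrocyclically to an oxatriene. The chosen strategy offers instead a C7 that is formed intramolecularly from C6 with a predictable geometry, and intermediates without a fragile 1,3-dicarbonyl unit.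

Alternative 2: The C7–C8 bond is cut. The precursor A5 is a 2H-pyran-3-carbaldehyde (the aldehyde on C8a is the future C8) with a 2-silyloxy-3-oxobutyl chain on C4a. A chiral triazolium-derived carbene converts the aldehyde into its Breslow intermediate, which adds to the methyl ketone. This closes the carbocycle and creates C7, giving the bicyclic ketol A4. For it: the tertiary ketol is formed directly and catalytically, the catalyst can in principle set C7 independently of C6, and the pyran is already present, so the end game is shorter. On these points it is stronger than the chosen route. Against it: the aldehyde of A5 is the carbonyl of a vinylogous formate (donor O2 through the diene) and is a poor electrophile for the carbene. The extended Breslow intermediate has redox outlets other than the benzoin addition. C6 in A5 is alpha to the ketone, carries a silyloxy group and an acidic hydrogen, and sits next to the vinylogously acidic C5, so epimerisation and elimination of silanol under the amine base are likely. Whether catalyst and C6 are matched for the trans product is open. The chosen strategy offers instead a relay from a purchased C6 stereocentre. Its only enolisable stage (7) comes before C8 and C7 exist.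

Alternative 3: The two ring bonds of the benzoate that flank the former alkyne carbons are cut. The C7 but-2-ynoate A7 reacts as dienophile with the ketene-acetal diene A8 on heating. The adduct aromatises by eliminating one of the two methoxy groups and gives A6, the target with the C6 hydroxyl silylated. For it: it avoids acylating a tertiary alcohol with a 2,6-disubstituted benzoyl donor, the weakest point of the chosen end game. Here Alternative 3 is clearly stronger. The regiochemistry follows from the polarised diene and the phenol appears unprotected. Against it: it does not make the core. A7 still needs the bicyclic ketol with both stereocentres, so another strategy must be added. The electron-rich diene is heated with a substrate that contains a dienone, a dienol ether and an enyne, all of which can compete. The arene costs several steps although the acid 15 can be bought. The chosen strategy uses the purchased acid in one acylation and keeps this cycloaddition in reserve as the fallback for step 13.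

Key step: step 10

Assumption: 1 (needed as the S antipode), 4, 11 (as the pure E isomer) and 15 are taken to be catalogue compounds.

## Route

Step 1
Reactants: 1 (S)-4-(tert-butyldimethylsilyloxy)cyclopent-2-en-1-one
Product: 2 (S)-4-(tert-butyldimethylsilyloxy)-2-(hydroxymethyl)cyclopent-2-en-1-one
Conditions: 37% aq. HCHO, imidazole, THF/H2O, rt
Reagents that add atoms: formaldehyde, C=O
Why: Morita–Baylis–Hillman hydroxymethylation: imidazole adds reversibly to C3, the enolate adds to formaldehyde and loss of imidazole restores the enone; the weak base does not touch the silyloxy stereocentre.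

Step 2
Reactants: 2 (S)-4-(tert-butyldimethylsilyloxy)-2-(hydroxymethyl)cyclopent-2-en-1-one
Product: 3 (S)-4-(tert-butyldimethylsilyloxy)-2-[(tert-butyldimethylsilyloxy)methyl]cyclopent-2-en-1-one
Conditions: TBSCl, imidazole, CH2Cl2, 0 °C
Reagents that add atoms: tert-butyldimethylsilyl chloride, CC(C)(C)[Si](C)(C)Cl
Why: Standard silylation of a primary allylic alcohol; the tert-butyldimethylsilyl ether is chosen because it must survive hexavalent chromium, an ylide and a copper Lewis acid and is removed together with the other silyl groups in step 14.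

Step 3
Reactants: 3 (S)-4-(tert-butyldimethylsilyloxy)-2-[(tert-butyldimethylsilyloxy)methyl]cyclopent-2-en-1-one; 4 ethynyltrimethylsilane
Product: 6 (4S)-4-(tert-butyldimethylsilyloxy)-2-[(tert-butyldimethylsilyloxy)methyl]-1-[(trimethylsilyl)ethynyl]cyclopent-2-en-1-ol (C1 epimers), via lithium (trimethylsilyl)acetylide 5 (not isolated)
Conditions: 4, n-BuLi, THF, −78 °C; then 3, −78 °C; aq. NH4Cl
Reagents that add atoms: none
Why: 1,2-addition of a lithium acetylide to an enone carbonyl; the weakly basic nucleophile at low temperature avoids elimination of silanol, and the new carbinol centre is of no consequence because it is removed in step 4.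

Step 4
Reactants: 6 (4S)-4-(tert-butyldimethylsilyloxy)-2-[(tert-butyldimethylsilyloxy)methyl]-1-[(trimethylsilyl)ethynyl]cyclopent-2-en-1-ol
Product: 7 (S)-5-(tert-butyldimethylsilyloxy)-2-[(tert-butyldimethylsilyloxy)methyl]-3-[(trimethylsilyl)ethynyl]cyclopent-2-en-1-one
Conditions: pyridinium chlorochromate, 4 Å MS, CH2Cl2, rt
Reagents that add atoms: pyridinium chlorochromate, [O-][Cr](=O)(=O)Cl.c1cc[nH+]cc1
Why: Babler–Dauben oxidative 1,3-transposition: the chromate ester of the tertiary allylic alcohol undergoes a [3,3] shift to the secondary allylic chromate, which is oxidised to the enone; the ketone now sits beside the silyloxy carbon, which thereby becomes C6, and no bond at that stereocentre is touched.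

Step 5
Reactants: 7 (S)-5-(tert-butyldimethylsilyloxy)-2-[(tert-butyldimethylsilyloxy)methyl]-3-[(trimethylsilyl)ethynyl]cyclopent-2-en-1-one
Product: 8 tert-butyl{[(1S)-3-[(tert-butyldimethylsilyloxy)methyl]-2-ethylidene-4-[(trimethylsilyl)ethynyl]cyclopent-3-en-1-yl]oxy}dimethylsilane (E/Z mixture)
Conditions: EtPPh3Br, KN(SiMe3)2, THF, 0 °C; then 7, 0 °C → rt
Reagents that add atoms: ethyltriphenylphosphonium bromide, [Br-].CC[P+](c1ccccc1)(c1ccccc1)c1ccccc1
Why: Wittig ethylidenation of a cyclopentanone-type carbonyl, as used on 17-keto steroids; the alkene geometry is immaterial because the CH carbon becomes the acetyl carbonyl, and addition of the ketone to preformed ylide at low temperature limits enolisation at C6.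

Step 6
Reactants: 8 tert-butyl{[(1S)-3-[(tert-butyldimethylsilyloxy)methyl]-2-ethylidene-4-[(trimethylsilyl)ethynyl]cyclopent-3-en-1-yl]oxy}dimethylsilane
Product: 9 1-[(1R,5S)-5-(tert-butyldimethylsilyloxy)-2-[(tert-butyldimethylsilyloxy)methyl]-1-hydroxy-3-[(trimethylsilyl)ethynyl]cyclopent-2-en-1-yl]ethan-1-ol (tertiary hydroxyl trans to the ring silyl ether; side-chain carbinol epimers)
Conditions: OsO4 (5 mol %), NMO, acetone/H2O, 0 °C → rt
Reagents that add atoms: osmium tetroxide, O=[Os](=O)(=O)=O; N-methylmorpholine N-oxide, C[N+]1([O-])CCOCC1; water, O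
Why: Upjohn dihydroxylation: the exocyclic trisubstituted alkene is the only reactive one, since the ring alkene is tetrasubstituted and conjugated with the alkyne and the propenyl group is not yet present; OsO4 attacks anti to the allylic C6 silyl ether (Kishi model), which places the C8 oxygen trans and the carbon chain cis to that ether.

Step 7
Reactants: 9 1-[(1R,5S)-5-(tert-butyldimethylsilyloxy)-2-[(tert-butyldimethylsilyloxy)methyl]-1-hydroxy-3-[(trimethylsilyl)ethynyl]cyclopent-2-en-1-yl]ethan-1-ol
Product: 10 1-[(1R,5S)-5-(tert-butyldimethylsilyloxy)-2-[(tert-butyldimethylsilyloxy)methyl]-3-ethynyl-1-hydroxycyclopent-2-en-1-yl]ethan-1-ol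
Conditions: K2CO3 (cat.), MeOH, 0 °C
Reagents that add atoms: none
Why: Methanolysis of the alkynyl C–Si bond; alkyl tert-butyldimethylsilyl ethers and the diol are stable, and the base is used on the diol and not on the later ketol.

Step 8
Reactants: 10 1-[(1R,5S)-5-(tert-butyldimethylsilyloxy)-2-[(tert-butyldimethylsilyloxy)methyl]-3-ethynyl-1-hydroxycyclopent-2-en-1-yl]ethan-1-ol; 11 (E)-1-bromoprop-1-ene
Product: 12 1-[(1R,5S)-5-(tert-butyldimethylsilyloxy)-2-[(tert-butyldimethylsilyloxy)methyl]-1-hydroxy-3-[(E)-pent-3-en-1-yn-1-yl]cyclopent-2-en-1-yl]ethan-1-ol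
Conditions: 11, Pd(PPh3)4 (5 mol %), CuI (10 mol %), i-Pr2NH, THF, rt
Reagents that add atoms: none
Why: Sonogashira coupling: zerovalent palladium inserts into the vinyl bromide with retention of the E geometry and the copper acetylide transfers the alkyne; free hydroxyl groups are tolerated.

Step 9
Reactants: 12 1-[(1R,5S)-5-(tert-butyldimethylsilyloxy)-2-[(tert-butyldimethylsilyloxy)methyl]-1-hydroxy-3-[(E)-pent-3-en-1-yn-1-yl]cyclopent-2-en-1-yl]ethan-1-ol
Product: 13 1-[(1S,5S)-5-(tert-butyldimethylsilyloxy)-2-[(tert-butyldimethylsilyloxy)methyl]-1-hydroxy-3-[(E)-pent-3-en-1-yn-1-yl]cyclopent-2-en-1-yl]ethan-1-one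
Conditions: SO3·pyridine, DMSO, i-Pr2NEt, CH2Cl2, 0 °C
Reagents that add atoms: none
Why: Parikh–Doering oxidation of the secondary hydroxyl of a secondary/tertiary diol to the alpha-ketol without glycol cleavage; both carbinol epimers converge on one ketone and the tertiary allylic alcohol is untouched.

Step 10
Reactants: 13 1-[(1S,5S)-5-(tert-butyldimethylsilyloxy)-2-[(tert-butyldimethylsilyloxy)methyl]-1-hydroxy-3-[(E)-pent-3-en-1-yn-1-yl]cyclopent-2-en-1-yl]ethan-1-one
Product: 14 (5S,6R)-5-(tert-butyldimethylsilyloxy)-2-[(tert-butyldimethylsilyloxy)methyl]-6-hydroxy-6-methyl-3-[(E)-pent-3-en-1-yn-1-yl]cyclohex-2-en-1-one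
Conditions: Cu(OTf)2 (20 mol %), 4 Å MS, ClCH2CH2Cl, rt → 50 °C
Reagents that add atoms: none
Why: Divalent copper binds the C8 hydroxyl and the acetyl oxygen in a five-membered chelate, which polarises the acetyl carbonyl and holds the two oxygens syn, so that the two ring bonds of C8 lie above and below the carbonyl plane; the C8–C6 bond then shifts to the acetyl carbon while the carbinol oxygen becomes the C8 ketone (alpha-ketol or acyloin rearrangement). The closest known reaction type is the Lewis-acid-promoted ring expansion of 1-acylcycloalkanols, classically the D-homoannulation of 17-hydroxy-20-keto steroids. The six-membered ring is not closed by a cyclisation: a 1,2-shift inserts the acetyl carbon between C8 and C6, so no Baldwin mode applies and the ring grows from five to six atoms. C6 migrates with retention, so the configuration bought with 1 is unchanged. The new stereocentre C7 is controlled by the C8 configuration of 13 together with the chelate geometry: with the acetyl group cis to the C6 silyl ether and the oxygens syn, C6 is delivered to the carbonyl face that leaves the C7 hydroxyl trans and the C7 methyl cis to the C6 silyl ether. The step needs selectivity between migration of C6 and of the alkenyl carbon C8a: migration of C8a would give a ketol whose ketone is out of conjugation and which can revert through the same manifold, whereas migration of C6 gives the ketone conjugated with C8a=C4a and the alkyne, the thermodynamic sink. Molecular sieves and the absence of protic acid should keep both silyl ethers intact.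

Step 11
Reactants: 15 4-hydroxy-2-methoxy-6-methylbenzoic acid
Product: 16 tert-butyldimethylsilyl 4-(tert-butyldimethylsilyloxy)-2-methoxy-6-methylbenzoate
Conditions: TBSCl (2.5 equiv), imidazole, DMF, rt
Reagents that add atoms: tert-butyldimethylsilyl chloride, CC(C)(C)[Si](C)(C)Cl
Why: Exhaustive silylation of phenol and carboxylic acid; the phenol must be masked so that the acid chloride cannot acylate itself.

Step 12
Reactants: 16 tert-butyldimethylsilyl 4-(tert-butyldimethylsilyloxy)-2-methoxy-6-methylbenzoate
Product: 17 4-(tert-butyldimethylsilyloxy)-2-methoxy-6-methylbenzoyl chloride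
Conditions: (COCl)2, DMF (cat.), CH2Cl2, 0 °C → rt; concentrate, use crude
Reagents that add atoms: oxalyl chloride, O=C(Cl)C(Cl)=O
Why: Conversion of a silyl ester into the acid chloride by the Vilsmeier chloroiminium salt under neutral conditions; no hydrogen chloride is formed, so the aryl silyl ether survives.

Step 13
Reactants: 14 (5S,6R)-5-(tert-butyldimethylsilyloxy)-2-[(tert-butyldimethylsilyloxy)methyl]-6-hydroxy-6-methyl-3-[(E)-pent-3-en-1-yn-1-yl]cyclohex-2-en-1-one; 17 4-(tert-butyldimethylsilyloxy)-2-methoxy-6-methylbenzoyl chloride
Product: 19 (1R,6S)-6-(tert-butyldimethylsilyloxy)-3-[(tert-butyldimethylsilyloxy)methyl]-1-methyl-2-oxo-4-[(E)-pent-3-en-1-yn-1-yl]cyclohex-3-en-1-yl 4-(tert-butyldimethylsilyloxy)-2-methoxy-6-methylbenzoate, via lithium alkoxide 18 (not isolated)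
Conditions: LiN(SiMe3)2, THF, −78 °C; then 17, −78 → 0 °C
Reagents that add atoms: none
Why: O-acylation of a preformed tertiary alkoxide; one equivalent of base removes only the hydroxyl proton, and 2,6-disubstituted benzoyl chlorides react through a loose, acylium-like transition state that is less sensitive to the bulk of the alkoxide; the C7 configuration is not involved.

Step 14
Reactants: 19 (1R,6S)-6-(tert-butyldimethylsilyloxy)-3-[(tert-butyldimethylsilyloxy)methyl]-1-methyl-2-oxo-4-[(E)-pent-3-en-1-yn-1-yl]cyclohex-3-en-1-yl 4-(tert-butyldimethylsilyloxy)-2-methoxy-6-methylbenzoate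
Product: 20 (1R,6S)-6-hydroxy-3-(hydroxymethyl)-1-methyl-2-oxo-4-[(E)-pent-3-en-1-yn-1-yl]cyclohex-3-en-1-yl 4-hydroxy-2-methoxy-6-methylbenzoate
Conditions: HF·pyridine, pyridine, THF, 0 °C → rt
Reagents that add atoms: none
Why: Global fluoride-mediated desilylation under mildly acidic conditions, which avoid retro-aldol cleavage and acyl shift; the di-ortho-substituted ester is shielded from attack by the neighbouring C6 hydroxyl, and any early conjugate closure of the freed C1 hydroxyl would lead to 21 and is harmless.

Step 15
Reactants: 20 (1R,6S)-6-hydroxy-3-(hydroxymethyl)-1-methyl-2-oxo-4-[(E)-pent-3-en-1-yn-1-yl]cyclohex-3-en-1-yl 4-hydroxy-2-methoxy-6-methylbenzoate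
Product: 21 (6S,7R)-6-hydroxy-7-methyl-8-oxo-3-[(E)-prop-1-en-1-yl]-5,6,7,8-tetrahydro-1H-isochromen-7-yl 4-hydroxy-2-methoxy-6-methylbenzoate (CNP0187389.4)
Conditions: Ph3PAuNTf2 (5 mol %), THF, rt
Reagents that add atoms: none
Why: Monovalent-gold-catalysed intramolecular hydroalkoxylation of the alkyne, 6-endo-dig: the C1 hydroxyl attacks the alkyne carbon remote from the ring (C3), which is the electrophilic terminus of the ynenone, and protodeauration gives the C3=C4 dienol ether; the C6 hydroxyl cannot reach the alkyne without forming a bridgehead alkene, and the phenol is remote.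

## Compound list

1 | (S)-4-(tert-butyldimethylsilyloxy)cyclopent-2-en-1-one | O=C1C=C[C@@H](O[Si](C)(C)C(C)(C)C)C1 | starting material
2 | (S)-4-(tert-butyldimethylsilyloxy)-2-(hydroxymethyl)cyclopent-2-en-1-one | O=C1C(CO)=C[C@@H](O[Si](C)(C)C(C)(C)C)C1 | intermediate
3 | (S)-4-(tert-butyldimethylsilyloxy)-2-[(tert-butyldimethylsilyloxy)methyl]cyclopent-2-en-1-one | O=C1C(CO[Si](C)(C)C(C)(C)C)=C[C@@H](O[Si](C)(C)C(C)(C)C)C1 | intermediate
4 | ethynyltrimethylsilane | C#C[Si](C)(C)C | starting material
5 | lithium (trimethylsilyl)acetylide | [Li]C#C[Si](C)(C)C | intermediate (not isolated)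
6 | (4S)-4-(tert-butyldimethylsilyloxy)-2-[(tert-butyldimethylsilyloxy)methyl]-1-[(trimethylsilyl)ethynyl]cyclopent-2-en-1-ol, C1 epimers | C[Si](C)(C)C#CC1(O)C(CO[Si](C)(C)C(C)(C)C)=C[C@@H](O[Si](C)(C)C(C)(C)C)C1 | intermediate
7 | (S)-5-(tert-butyldimethylsilyloxy)-2-[(tert-butyldimethylsilyloxy)methyl]-3-[(trimethylsilyl)ethynyl]cyclopent-2-en-1-one | C[Si](C)(C)C#CC1=C(CO[Si](C)(C)C(C)(C)C)C(=O)[C@@H](O[Si](C)(C)C(C)(C)C)C1 | intermediate
8 | tert-butyl{[(1S)-3-[(tert-butyldimethylsilyloxy)methyl]-2-ethylidene-4-[(trimethylsilyl)ethynyl]cyclopent-3-en-1-yl]oxy}dimethylsilane, E/Z mixture | C[Si](C)(C)C#CC1=C(CO[Si](C)(C)C(C)(C)C)C(=CC)[C@@H](O[Si](C)(C)C(C)(C)C)C1 | intermediate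
9 | 1-[(1R,5S)-5-(tert-butyldimethylsilyloxy)-2-[(tert-butyldimethylsilyloxy)methyl]-1-hydroxy-3-[(trimethylsilyl)ethynyl]cyclopent-2-en-1-yl]ethan-1-ol, side-chain carbinol epimers | C[Si](C)(C)C#CC1=C(CO[Si](C)(C)C(C)(C)C)[C@@](O)(C(C)O)[C@@H](O[Si](C)(C)C(C)(C)C)C1 | intermediate
10 | 1-[(1R,5S)-5-(tert-butyldimethylsilyloxy)-2-[(tert-butyldimethylsilyloxy)methyl]-3-ethynyl-1-hydroxycyclopent-2-en-1-yl]ethan-1-ol | C#CC1=C(CO[Si](C)(C)C(C)(C)C)[C@@](O)(C(C)O)[C@@H](O[Si](C)(C)C(C)(C)C)C1 | intermediate
11 | (E)-1-bromoprop-1-ene | C/C=C/Br | starting material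
12 | 1-[(1R,5S)-5-(tert-butyldimethylsilyloxy)-2-[(tert-butyldimethylsilyloxy)methyl]-1-hydroxy-3-[(E)-pent-3-en-1-yn-1-yl]cyclopent-2-en-1-yl]ethan-1-ol | C/C=C/C#CC1=C(CO[Si](C)(C)C(C)(C)C)[C@@](O)(C(C)O)[C@@H](O[Si](C)(C)C(C)(C)C)C1 | intermediate
13 | 1-[(1S,5S)-5-(tert-butyldimethylsilyloxy)-2-[(tert-butyldimethylsilyloxy)methyl]-1-hydroxy-3-[(E)-pent-3-en-1-yn-1-yl]cyclopent-2-en-1-yl]ethan-1-one (acetyl cis to the C6 silyl ether) | C/C=C/C#CC1=C(CO[Si](C)(C)C(C)(C)C)[C@@](O)(C(C)=O)[C@@H](O[Si](C)(C)C(C)(C)C)C1 | intermediate
14 | (5S,6R)-5-(tert-butyldimethylsilyloxy)-2-[(tert-butyldimethylsilyloxy)methyl]-6-hydroxy-6-methyl-3-[(E)-pent-3-en-1-yn-1-yl]cyclohex-2-en-1-one | C/C=C/C#CC1=C(CO[Si](C)(C)C(C)(C)C)C(=O)[C@](C)(O)[C@@H](O[Si](C)(C)C(C)(C)C)C1 | intermediate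
15 | 4-hydroxy-2-methoxy-6-methylbenzoic acid | Cc1cc(O)cc(OC)c1C(O)=O | starting material
16 | tert-butyldimethylsilyl 4-(tert-butyldimethylsilyloxy)-2-methoxy-6-methylbenzoate | Cc1cc(O[Si](C)(C)C(C)(C)C)cc(OC)c1C(=O)O[Si](C)(C)C(C)(C)C | intermediate
17 | 4-(tert-butyldimethylsilyloxy)-2-methoxy-6-methylbenzoyl chloride | Cc1cc(O[Si](C)(C)C(C)(C)C)cc(OC)c1C(Cl)=O | intermediate
18 | lithium alkoxide of 14 at the C7 oxygen | C/C=C/C#CC1=C(CO[Si](C)(C)C(C)(C)C)C(=O)[C@](C)(O[Li])[C@@H](O[Si](C)(C)C(C)(C)C)C1 | intermediate (not isolated)
19 | (1R,6S)-6-(tert-butyldimethylsilyloxy)-3-[(tert-butyldimethylsilyloxy)methyl]-1-methyl-2-oxo-4-[(E)-pent-3-en-1-yn-1-yl]cyclohex-3-en-1-yl 4-(tert-butyldimethylsilyloxy)-2-methoxy-6-methylbenzoate | C/C=C/C#CC1=C(CO[Si](C)(C)C(C)(C)C)C(=O)[C@](C)(OC(=O)c2c(C)cc(O[Si](C)(C)C(C)(C)C)cc2OC)[C@@H](O[Si](C)(C)C(C)(C)C)C1 | intermediate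
20 | (1R,6S)-6-hydroxy-3-(hydroxymethyl)-1-methyl-2-oxo-4-[(E)-pent-3-en-1-yn-1-yl]cyclohex-3-en-1-yl 4-hydroxy-2-methoxy-6-methylbenzoate | C/C=C/C#CC1=C(CO)C(=O)[C@](C)(OC(=O)c2c(C)cc(O)cc2OC)[C@@H](O)C1 | intermediate
21 | (6S,7R)-6-hydroxy-7-methyl-8-oxo-3-[(E)-prop-1-en-1-yl]-5,6,7,8-tetrahydro-1H-isochromen-7-yl 4-hydroxy-2-methoxy-6-methylbenzoate | C/C=C/C1=CC2=C(CO1)C(=O)[C@](C)(OC(=O)c1c(C)cc(O)cc1OC)[C@@H](O)C2 | target

## Step count and least certain steps

Total: 15 steps. Longest linear sequence: 13 steps (steps 1–10 and 13–15). The acid branch (steps 11 and 12) joins at step 13.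

Step 10 (key step). The most likely failure is competing migration of the alkenyl carbon C8a. C6 carries an oxygen and is the poorer migrating group, so the shift may first go the other way and return only slowly. If the manifold becomes reversible, or a non-chelated rotamer reacts, stereochemical fidelity at C7 is lost. Loss of a silyl ether through adventitious triflic acid is a lesser risk. Fallback: the same ring expansion run on the other C8 epimer through the non-chelated alkoxide, where the epimeric centre and the opposite (anti) rotamer cancel. It sets out from 7. 1-Ethoxyvinyllithium is added to the ketone anti to the C6 silyl ether to give the enol ether carbinol F1. Dilute acid hydrolysis gives the C8-epimeric acetyl carbinol F2. K2CO3 in methanol gives the terminal alkyne F3. Sonogashira coupling with 11 gives the C8 epimer of the precursor, F4. Rearrangement of its potassium alkoxide (KN(SiMe3)2, crown ether, THF, low temperature), in which the C–O and C=O dipoles are opposed, should deliver C6 to the same carbonyl face as in the chelated reaction of 13. The fallback comes back to the route at 14.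

Step 1. The catalyst must add to C3 next to the silyloxy carbon. Slow conversion, elimination of silanol from the enone and erosion of the stereocentre by gamma-deprotonation are the likely failures. Fallback, setting out from 1: alpha-iodination with iodine and pyridine gives the iodo enone F5. Stille coupling with (tributylstannyl)methanol and Pd(PPh3)4 returns to the route at 2.

Step 5. The ylide is basic and the ketone is hindered and enolisable at C6. Enolisation in place of addition would lower conversion and, worse, erode the configuration at C6, the only stereocentre at that point. Fallback, setting out from 7: CeCl3-mediated addition of 1-(trimethylsilyl)ethylmagnesium chloride, a non-basic nucleophile, gives the beta-hydroxysilane F6. Peterson elimination returns to the route at 8.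

Step 13. A tertiary alkoxide meets a 2,6-disubstituted acyl chloride, so the acyl transfer may simply be too slow. During a slow reaction the C6 silyl group can shift to the C7 alkoxide, so that the wrong oxygen is acylated, and the alkoxide can undergo ring contraction by the reverse ketol shift. Fallback, setting out from 14: the tertiary alcohol is esterified with the small but-2-ynoic acid (carbodiimide coupling) to the ynoate F7. The benzoate ring is then built on it by Diels–Alder reaction with the diene A8 and aromatisation, giving the free-phenol benzoate F8. The ynenone alkyne is the less activated dienophile. F8 is taken through the conditions of step 14 and comes back to the route at 20.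

Step 15. The unprotected substrate may close with the wrong regiochemistry (5-exo), the phenol and diol may sequester the catalyst, or trace acid may degrade the dienol ether once formed. Fallback, setting out from 19: the primary silyl ether alone is removed with camphorsulfonic acid in methanol to give the primary alcohol F9. The ring is closed by conjugate (1,6) addition of the C1 hydroxyl to the ynenone under a catalytic amidine base, which the protected substrate tolerates, to give the bis-silyl isochromene F10. HF·pyridine then removes the two remaining silyl groups, and the fallback comes back to the route at 21.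

## Further compounds

F1 | step 10 | 1-(1-ethoxyvinyl) carbinol from 7, carbinol hydroxyl cis to the C6 silyl ether | C[Si](C)(C)C#CC1=C(CO[Si](C)(C)C(C)(C)C)[C@](O)(C(=C)OCC)[C@@H](O[Si](C)(C)C(C)(C)C)C1
F2 | step 10 | C8-epimeric acetyl carbinol with trimethylsilyl alkyne (acetyl trans to the C6 silyl ether) | C[Si](C)(C)C#CC1=C(CO[Si](C)(C)C(C)(C)C)[C@](O)(C(C)=O)[C@@H](O[Si](C)(C)C(C)(C)C)C1
F3 | step 10 | C8-epimeric acetyl carbinol with terminal alkyne | C#CC1=C(CO[Si](C)(C)C(C)(C)C)[C@](O)(C(C)=O)[C@@H](O[Si](C)(C)C(C)(C)C)C1
F4 | step 10 | C8 epimer of 13 | C/C=C/C#CC1=C(CO[Si](C)(C)C(C)(C)C)[C@](O)(C(C)=O)[C@@H](O[Si](C)(C)C(C)(C)C)C1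
F5 | step 1 | (S)-4-(tert-butyldimethylsilyloxy)-2-iodocyclopent-2-en-1-one | O=C1C(I)=C[C@@H](O[Si](C)(C)C(C)(C)C)C1
F6 | step 5 | beta-hydroxysilane from 7, diastereomer mixture at the two new centres | C[Si](C)(C)C#CC1=C(CO[Si](C)(C)C(C)(C)C)C(O)(C(C)[Si](C)(C)C)[C@@H](O[Si](C)(C)C(C)(C)C)C1
F7 | step 13 | but-2-ynoate of 14 | C/C=C/C#CC1=C(CO[Si](C)(C)C(C)(C)C)C(=O)[C@](C)(OC(=O)C#CC)[C@@H](O[Si](C)(C)C(C)(C)C)C1
F8 | step 13 | 19 with the phenol free | C/C=C/C#CC1=C(CO[Si](C)(C)C(C)(C)C)C(=O)[C@](C)(OC(=O)c2c(C)cc(O)cc2OC)[C@@H](O[Si](C)(C)C(C)(C)C)C1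
F9 | step 15 | 19 with the C1 hydroxyl free | C/C=C/C#CC1=C(CO)C(=O)[C@](C)(OC(=O)c2c(C)cc(O[Si](C)(C)C(C)(C)C)cc2OC)[C@@H](O[Si](C)(C)C(C)(C)C)C1
F10 | step 15 | 21 with the phenol and the C6 hydroxyl silylated | C/C=C/C1=CC2=C(CO1)C(=O)[C@](C)(OC(=O)c1c(C)cc(O[Si](C)(C)C(C)(C)C)cc1OC)[C@@H](O[Si](C)(C)C(C)(C)C)C2
A1 | alternative 1 | 21 with the phenol as tert-butyldimethylsilyl ether | C/C=C/C1=CC2=C(CO1)C(=O)[C@](C)(OC(=O)c1c(C)cc(O[Si](C)(C)C(C)(C)C)cc1OC)[C@@H](O)C2
A2 | alternative 1 | 2-methyl-1-[4-methyl-6-[(E)-prop-1-enyl]-2H-pyran-3-yl]-1,3-dioxopropan-2-yl 4-(tert-butyldimethylsilyloxy)-2-methoxy-6-methylbenzoate, C7 as in 21 | C/C=C/C1=CC(C)=C(CO1)C(=O)[C@](C)(OC(=O)c1c(C)cc(O[Si](C)(C)C(C)(C)C)cc1OC)C=O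
A3 | alternative 1 | silyl dienol ether of A2 with exocyclic methylene on C4a | C/C=C/C1=CC(=C)C(CO1)=C(O[Si](C)(C)C(C)(C)C)[C@](C)(OC(=O)c1c(C)cc(O[Si](C)(C)C(C)(C)C)cc1OC)C=O
A4 | alternative 2 | (6S,7R)-6-(tert-butyldimethylsilyloxy)-7-hydroxy-7-methyl-3-[(E)-prop-1-enyl]-6,7-dihydro-1H-isochromen-8(5H)-one | C/C=C/C1=CC2=C(CO1)C(=O)[C@](C)(O)[C@@H](O[Si](C)(C)C(C)(C)C)C2
A5 | alternative 2 | 4-[(2S)-2-(tert-butyldimethylsilyloxy)-3-oxobutyl]-6-[(E)-prop-1-enyl]-2H-pyran-3-carbaldehyde | C/C=C/C1=CC(C[C@H](O[Si](C)(C)C(C)(C)C)C(C)=O)=C(CO1)C=O
A6 | alternative 3 | 21 with the C6 hydroxyl as tert-butyldimethylsilyl ether | C/C=C/C1=CC2=C(CO1)C(=O)[C@](C)(OC(=O)c1c(C)cc(O)cc1OC)[C@@H](O[Si](C)(C)C(C)(C)C)C2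
A7 | alternative 3 | C7 but-2-ynoate of the C6-silylated bicyclic ketol | C/C=C/C1=CC2=C(CO1)C(=O)[C@](C)(OC(=O)C#CC)[C@@H](O[Si](C)(C)C(C)(C)C)C2
A8 | alternative 3 | 1,1-dimethoxy-3-(trimethylsilyloxy)buta-1,3-diene | C=C(O[Si](C)(C)C)C=C(OC)OC
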